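## Retrosynthetic overview

1. Target 12 ⇒ acyclic octa-1,7-diene 11 by ring-closing metathesis; the cyclohexene is the only ring formed, and it is formed last.
2. 11 ⇒ ketone 7 + 3-bromopropenyl acetate 9. The bond between the tertiary carbinol carbon and the adjacent CH(OAc) is made by a γ-acetoxyallylindium, in which the acrolein carbonyl carbon acts as a nucleophile towards the ketone carbon. This one step sets both new stereocentres.
3. 7 ⇒ 6-iodo-sorbofuranose 4 by zinc reductive fragmentation, which unmasks the C2 ketone and the terminal alkene; sorbose C3 and C4 become the CH(OAc) and CH(OBz) carbons of the target.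
4. 4 ⇒ diacetone-L-sorbose 1; 9 ⇒ acrolein 8 + acetyl bromide.

Assumption: diacetone-L-sorbose (1) and acrolein (8) are bought; 3-bromopropenyl acetate (9) is made in one step.

Atom labels used below (target ring): C1 = C(OH)(CH2OBz), C2 = CH(OAc) next to the alkene, C3=C4, C5 = CH(OBz), C6 = CH(OAc). Sorbose C1/C2/C3/C4/C5 become CH2OBz/C1/C6/C5/C4 of the target.

## Route

Step 1
Reactants: 1 2,3:4,6-di-O-isopropylidene-α-L-sorbofuranose
Product: 2 2,3-O-isopropylidene-α-L-sorbofuranose
Conditions: AcOH/H2O (3:2), 40 °C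
Reagents that add atoms: water O
Why: Selective acetal hydrolysis, because the six-membered 4,6-dioxane acetonide is far more labile than the cis-fused 2,3-dioxolane anchored at the anomeric carbon; no stereocentre is touched.

Step 2
Reactants: 2 2,3-O-isopropylidene-α-L-sorbofuranose
Product: 3 6-deoxy-6-iodo-2,3-O-isopropylidene-α-L-sorbofuranose
Conditions: PPh3, I2, imidazole, THF, 0 °C → rt
Reagents that add atoms: iodine II
Why: Appel-type (Garegg–Samuelsson) iodination by SN2 at the unhindered primary C6, while the other primary carbon C1 is neopentyl-like next to the quaternary ketal carbon and C4 is secondary (the same 6-selectivity is known for sulfonylation of this triol).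

Step 3
Reactants: 3 6-deoxy-6-iodo-2,3-O-isopropylidene-α-L-sorbofuranose
Product: 4 1,4-di-O-benzoyl-6-deoxy-6-iodo-2,3-O-isopropylidene-α-L-sorbofuranose
Conditions: BzCl, pyridine, DMAP (cat.), CH2Cl2, 0 °C → rt
Reagents that add atoms: benzoyl chloride O=C(Cl)c1ccccc1
Why: DMAP-catalysed acylation of the two remaining hydroxyls installs both benzoates of the target in their final positions (O1 → CH2OBz, O4 → C5-OBz).

Step 4
Reactants: 4 1,4-di-O-benzoyl-6-deoxy-6-iodo-2,3-O-isopropylidene-α-L-sorbofuranose
Product: 6 (3S,4R)-3-hydroxy-2-oxohex-5-ene-1,4-diyl dibenzoate, via C6 alkylzinc iodide 5 (not isolated)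
Conditions: Zn dust (activated), THF/H2O (4:1), sonication, 40 °C
Reagents that add atoms: none
Why: Bernet–Vasella reductive fragmentation, in which zinc insertion at C6–I and β-elimination of the ring oxygen give the C5=C6 alkene, and the resulting C2 hemiketal alkoxide collapses to the ketone with loss of acetone from the 2,3-acetonide, freeing O3; C3 and C4 are untouched.

Step 5
Reactants: 6 (3S,4R)-3-hydroxy-2-oxohex-5-ene-1,4-diyl dibenzoate
Product: 7 (3S,4R)-3-acetoxy-2-oxohex-5-ene-1,4-diyl dibenzoate
Conditions: Ac2O, Sc(OTf)3 (1 mol %), MeCN, −20 °C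
Reagents that add atoms: acetic anhydride CC(=O)OC(C)=O
Why: Fast Lewis-acid-catalysed acetylation of the secondary α-ketol hydroxyl under base-free conditions, which avoids E1cB loss of the benzoate β to the ketone and outruns benzoyl migration; no stereocentre is touched.

Step 6
Reactants: 8 acrolein
Product: 9 3-bromoprop-1-en-1-yl acetate (E/Z mixture)
Conditions: AcBr, ZnCl2 (cat.), CH2Cl2, −20 °C → rt
Reagents that add atoms: acetyl bromide CC(=O)Br
Why: Lewis-acid-catalysed 1,4-addition of the acyl bromide across the enal (O-acylation, bromide to C3) gives the enol-acetate allyl bromide; the E/Z ratio is irrelevant because the derived allylindium equilibrates.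

Step 7
Reactants: 7 (3S,4R)-3-acetoxy-2-oxohex-5-ene-1,4-diyl dibenzoate; 9 3-bromoprop-1-en-1-yl acetate
Product: 11 (3S,4R,5S,6R)-3,5-diacetoxy-6-(benzoyloxy)-4-[(benzoyloxy)methyl]-4-hydroxyocta-1,7-diene, via 3-acetoxyallylindium dibromide 10 (not isolated)
Conditions: In powder (2 equiv), 9 (3 equiv), THF, 0 °C → rt; pH 7 buffer work-up
Reagents that add atoms: none
Why: Proposed new method: indium metal inserts into the allylic C–Br bond of 9 to give γ-acetoxyallylindium 10, in which the former carbonyl carbon of acrolein is nucleophilic (an α-oxyallyl anion), and this adds through its oxygen-bearing carbon to the ketone carbon of 7, activated by two α-acyloxy groups, in a closed chair transition state (Barbier-type acyloxyallylation; closest known reaction type is the indium-mediated addition of 3-bromopropenyl esters to aldehydes, including sugar-derived enals); the face is set by polar Felkin–Anh (Cornforth) control with the non-chelating α-OAc anti to the incoming carbon, giving the tertiary carbinol erythro to that acetate (4R, ring-cis), and the new CH(OAc) is set 3S (threo to the new OH, ring-trans) because the branched chain sits equatorial, CH2OBz axial, and the internally chelated Z-enol acetate terminus places its OAc axial, anti to the axial CH2OBz.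

Step 8
Reactants: 11 (3S,4R,5S,6R)-3,5-diacetoxy-6-(benzoyloxy)-4-[(benzoyloxy)methyl]-4-hydroxyocta-1,7-diene
Product: 12 [(1R,2S,5R,6S)-2,6-diacetoxy-5-(benzoyloxy)-1-hydroxycyclohex-3-en-1-yl]methyl benzoate
Conditions: second-generation Grubbs catalyst (H2IMes)(PCy3)Cl2Ru=CHPh (5 mol %), CH2Cl2 (5 mM), 40 °C
Reagents that add atoms: none
Why: Ring-closing metathesis of two monosubstituted alkenes to a strain-free cyclohexene with loss of ethylene, tolerant of the esters and the free tertiary alcohol; all four stereocentres are carried over unchanged.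

## Compound list

1 | 2,3:4,6-di-O-isopropylidene-α-L-sorbofuranose (diacetone-L-sorbose) | OC[C@]12OC(C)(C)O[C@H]1[C@@H]1OC(C)(C)OC[C@@H]1O2 | starting material
2 | 2,3-O-isopropylidene-α-L-sorbofuranose | OC[C@]12OC(C)(C)O[C@H]1[C@H](O)[C@H](CO)O2 | intermediate
3 | 6-deoxy-6-iodo-2,3-O-isopropylidene-α-L-sorbofuranose | OC[C@]12OC(C)(C)O[C@H]1[C@H](O)[C@H](CI)O2 | intermediate
4 | 1,4-di-O-benzoyl-6-deoxy-6-iodo-2,3-O-isopropylidene-α-L-sorbofuranose | O=C(OC[C@]12OC(C)(C)O[C@H]1[C@H](OC(=O)c3ccccc3)[C@H](CI)O2)c1ccccc1 | intermediate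
5 | C6 alkylzinc iodide of 4 (not isolated) | O=C(OC[C@]12OC(C)(C)O[C@H]1[C@H](OC(=O)c3ccccc3)[C@H](C[Zn]I)O2)c1ccccc1 | intermediate
6 | (3S,4R)-3-hydroxy-2-oxohex-5-ene-1,4-diyl dibenzoate | C=C[C@@H](OC(=O)c1ccccc1)[C@H](O)C(=O)COC(=O)c1ccccc1 | intermediate
7 | (3S,4R)-3-acetoxy-2-oxohex-5-ene-1,4-diyl dibenzoate | C=C[C@@H](OC(=O)c1ccccc1)[C@H](OC(C)=O)C(=O)COC(=O)c1ccccc1 | intermediate
8 | acrolein | C=CC=O | starting material
9 | 3-bromoprop-1-en-1-yl acetate (E/Z mixture) | CC(=O)OC=CCBr | intermediate
10 | (Z)-3-acetoxyallylindium dibromide (not isolated; drawn as the monoallyl component of the sesquibromide) | CC(=O)O/C=C\C[In](Br)Br | intermediate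
11 | (3S,4R,5S,6R)-3,5-diacetoxy-6-(benzoyloxy)-4-[(benzoyloxy)methyl]-4-hydroxyocta-1,7-diene | C=C[C@@H](OC(=O)c1ccccc1)[C@H](OC(C)=O)[C@@](O)(COC(=O)c1ccccc1)[C@@H](OC(C)=O)C=C | intermediate
12 | [(1R,2S,5R,6S)-2,6-diacetoxy-5-(benzoyloxy)-1-hydroxycyclohex-3-en-1-yl]methyl benzoate (1-OH/6-OAc cis, 1-OH/2-OAc trans, 5-OBz/6-OAc trans) | CC(=O)O[C@H]1C=C[C@@H](OC(=O)c2ccccc2)[C@H](OC(C)=O)[C@@]1(O)COC(=O)c1ccccc1 | target

## Step count and risks

Total: 8 steps. Longest linear sequence: 7 steps (steps 1–5, 7, 8 from 1); step 6 is a one-step branch to reagent 9.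

**Step 7 (most at risk).** Acyloxyallylindium additions are established for aldehydes, not for an α,α'-diacyloxy ketone. The step must control the attacking face, the syn/anti sense, and avoid acetyl migration onto the tertiary indium alkoxide. Fallback, setting out from 7 and returning at 11: replace the equilibrating Barbier reagent by a geometrically fixed, reagent-controlled one. Add 7 at −78 °C to preformed [(Z)-γ-(methoxymethoxy)allyl]diisopinocampheylborane (from allyl methoxymethyl ether, sec-BuLi, Ipc2BOMe and BF3·OEt2; the antipode matched to the Felkin face, ethanolamine work-up). This should give the syn adduct as the methoxymethyl-protected diene F1. Cleavage of the methoxymethyl ether with TMSBr in CH2Cl2 at −30 °C gives the diol diene F2. Selective acetylation of its secondary hydroxyl (Ac2O, Sc(OTf)3, −20 °C) then gives 11.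

**Step 4.** The acetonide-bearing hemiketal must collapse cleanly, and the free α-ketol 6 could suffer O4→O3 benzoyl migration or reduction. Fallback, setting out from 4 and returning at 7 (bypassing 6): acid-catalysed methanolysis of 4 (AcCl in MeOH, 0 °C → rt) exchanges the acetonide for a methyl glycoside, giving methyl 1,4-di-O-benzoyl-6-deoxy-6-iodo-L-sorbofuranoside F3 (anomeric mixture, free 3-OH). Acetylation gives methyl 3-O-acetyl-1,4-di-O-benzoyl-6-deoxy-6-iodo-L-sorbofuranoside F4. The classical Bernet–Vasella fragmentation of this fully acylated methyl glycoside (Zn, THF/H2O, sonication) then delivers 7 directly.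

**Step 2.** Iodination at C6 must beat the other primary hydroxyl (C1). Fallback, setting out from 1 and returning at 4: remove the competition by benzoylating first. BzCl/pyridine on 1 gives 1-O-benzoyl-2,3:4,6-di-O-isopropylidene-α-L-sorbofuranose F5. Selective hydrolysis of the 4,6-acetonide (aqueous AcOH, 40 °C) gives 1-O-benzoyl-2,3-O-isopropylidene-α-L-sorbofuranose F6. Its only primary hydroxyl is iodinated (PPh3, I2, imidazole) to give 1-O-benzoyl-6-deoxy-6-iodo-2,3-O-isopropylidene-α-L-sorbofuranose F7, and benzoylation of O4 gives 4.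

Further compounds
F1 | step 7 | (3S,4R,5S,6R)-5-acetoxy-6-(benzoyloxy)-4-[(benzoyloxy)methyl]-4-hydroxy-3-(methoxymethoxy)octa-1,7-diene | C=C[C@@H](OC(=O)c1ccccc1)[C@H](OC(C)=O)[C@@](O)(COC(=O)c1ccccc1)[C@@H](OCOC)C=C
F2 | step 7 | (3S,4R,5S,6R)-5-acetoxy-6-(benzoyloxy)-4-[(benzoyloxy)methyl]-3,4-dihydroxyocta-1,7-diene | C=C[C@@H](OC(=O)c1ccccc1)[C@H](OC(C)=O)[C@@](O)(COC(=O)c1ccccc1)[C@@H](O)C=C
F3 | step 4 | methyl 1,4-di-O-benzoyl-6-deoxy-6-iodo-L-sorbofuranoside (anomeric mixture) | COC1(COC(=O)c2ccccc2)O[C@@H](CI)[C@@H](OC(=O)c2ccccc2)[C@@H]1O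
F4 | step 4 | methyl 3-O-acetyl-1,4-di-O-benzoyl-6-deoxy-6-iodo-L-sorbofuranoside (anomeric mixture) | COC1(COC(=O)c2ccccc2)O[C@@H](CI)[C@@H](OC(=O)c2ccccc2)[C@@H]1OC(C)=O
F5 | step 2 | 1-O-benzoyl-2,3:4,6-di-O-isopropylidene-α-L-sorbofuranose | O=C(OC[C@]12OC(C)(C)O[C@H]1[C@@H]1OC(C)(C)OC[C@@H]1O2)c1ccccc1
F6 | step 2 | 1-O-benzoyl-2,3-O-isopropylidene-α-L-sorbofuranose | O=C(OC[C@]12OC(C)(C)O[C@H]1[C@H](O)[C@H](CO)O2)c1ccccc1
F7 | step 2 | 1-O-benzoyl-6-deoxy-6-iodo-2,3-O-isopropylidene-α-L-sorbofuranose | O=C(OC[C@]12OC(C)(C)O[C@H]1[C@H](O)[C@H](CI)O2)c1ccccc1
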